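A small charge of X, 0.2 mol% of the J, has to carry the flask.

| flask | J | X | remark | time |
|---|---|---|---|---|
| south-east | 0.050 M | 0.28 mol% | run made earlier |  |
| west | 0.050 M | 0.44 mol% | run made earlier |  |
| north-west | 0.10 M | 0.2 mol% | run made earlier |  |
| flask | 0.050 M | 0.2 mol% |  | 2.0 h |

| run | time / min | Z / % | E / % |
|---|---|---|---|
| south-east | 8.00 | 12.4 | 14.4 |
| south-east | 25.0 | 18.1 | 24.3 |
| south-east | 40.0 | 18.3 | 26.7 |
| south-east | 60.0 | 19.5 | 28.0 |
| south-east | 90.0 | 20.0 | 28.2 |
| south-east | 120 | 18.3 | 29.6 |
| west | 10.0 | 16.2 | 18.1 |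
| west | 15.0 | 18.1 | 20.7 |
| west | 25.0 | 18.6 | 25.1 |
| west | 40.0 | 20.0 | 26.4 |
| west | 80.0 | 20.4 | 28.1 |
| west | 120 | 19.9 | 29.0 |
| north-west | 10.0 | 15.0 | 18.2 |
| north-west | 30.0 | 19.8 | 25.4 |
| north-west | 60.0 | 20.5 | 27.9 |
| north-west | 80.0 | 19.8 | 28.6 |
| north-west | 120 | 20.3 | 28.8 |

(scatter of a reading: 0.5 percentage points)

* share of Z in Z plus E at 20 s
* share of Z in Z plus E at 6.0 min
* share of Z in Z plus E at 2.0 h
* which of Z and E there is more of at 2.0 h

- the numbers in the tables scatter by 0.5 percentage points (one standard deviation)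

The north-west run holds 0.2 mol% on 0.10 M of J, yet at 10.0 min it shows Z 15.0% and E 18.2%, close to the west run's 16.2% and 18.1%. X therefore seems to count per volume, so each run is rescaled to the flask's J as a loading n. The north-west run then has 0.4 mol%, about the west value, and the flask lies below every earlier run.

Let s be the share of Z in Z plus E, pooled from 60.0 min on. The west and north-west runs give S = 41.5%, the first estimate for the flask. The objection is south-east, which gives 40.3%, lower, with Z at 19.5% and then 18.3%, not rising.

Suppose, then, that X is lost first-order. Its time integral scales with n, and if the approach to S is pseudo-first-order in working X, the fractional shortfall 1 − s/S falls as exp(−n/n*). South-east's shortfall of 2.94% gives the catalyst yardstick n* = 0.079 mol%, the loading that cuts the shortfall by a factor e. This reckoning puts the flask's end share at 38.1%.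

Two objections remain. S assumed finished runs, but the rule leaves north-west short by 0.27 percentage points, under the scatter. The south-east gap is itself poorly read, and multiplying it by 0.5 or 2 moves the estimate to 39.4% or 36.0%. The rule speaks of the end share, not of earlier times.

The forecast, “Treating the two as parallel channels”, puts the share of Z in Z plus E at 50% at 20 s, 48% at 6.0 min and 41% at 2.0 h (range 39% to 43%), the last above the reckoning here, with E ahead.

The flask gives a share of 7.19% at 20 s, 39.8% at 6.0 min and 37.2% at 2.0 h, with E at 29.5% and Z at 17.5% at 2.0 h.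

    J ⇌ E (K = 1.10, k = 0.0340 min⁻¹)
    E + X ⇌ Z + X, rate k2*[X]*[E] forward; the back reaction follows from the equilibrium constant (K = 0.730, k = 580 M⁻¹ min⁻¹)
    Z + X ⇌ L + X, rate k3*[X]*[Z] forward; the back reaction follows from the equilibrium constant (K = 1.20, k = 1400 M⁻¹ min⁻¹)
    L ⇌ J (k = 0.130 min⁻¹)
    X → Q (k = 0.100 min⁻¹)

At 1.00 h the flask holds 0.248% of its catalyst charge as X and 99.8% as Q. The yardstick 0.079 mol% put this flask at 38.1% against its 37.2%. For a neighbour flask charged with 0.08 mol% of X, the same yardstick gives an end share of 26.4%, and that neighbour flask gives 26.5%.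

The numbers in the tables are calculated for an exercise; noise was put on by code.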